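Thursday's flask takes its E over 3.0 min, while Sunday's has it all at the start, and I want to know what that delay costs in J.

| flask | E | D | remark | time |
|---|---|---|---|---|
| violet | 0.10 M | 1.1 equiv | run made earlier |  |
| red | 0.050 M | 1.1 equiv | run made earlier |  |
| Thursday's | 0.10 M (fed, over 3.0 min) | 1.10 equiv | all else is in the flask from the start; the feed brings no volume worth counting | 4.0 min |
| Sunday's | 0.10 M | 1.10 equiv | everything together at the start | 4.0 min |
| Monday's | 0.10 M | 1.10 equiv (fed, over 3.0 min) | all else is in the flask from the start; the feed brings no volume worth counting | 4.0 min |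
| Saturday's | 0.10 M | 1.10 equiv (in portions, 2, over 3.0 min) | first portion at the start, last at 3.0 min | 4.0 min |

violet run (percent of the E charged)

| time / min | J / % | E / % |
|---|---|---|
| 0.167 | 0.3 | 32.3 |
| 0.333 | 5.0 | 8.3 |
| 0.667 | 22.8 | 1.0 |
| 1.00 | 35.5 | 0 |
| 1.33 | 47.1 | 0 |
| 2.00 | 62.8 | 0 |
| 2.50 | 68.8 | 1.5 |

red run (percent of the E charged)

| time / s | J / % | E / % |
|---|---|---|
| 10.0 | 1.2 | 32.6 |
| 20.0 | 4.0 | 11.4 |
| 30.0 | 6.6 | 3.6 |
| 40.0 | 15.6 | 1.7 |
| 50.0 | 20.8 | 0 |
| 60.0 | 22.8 | 0 |
| 80.0 | 34.2 | 0 |

(each reading ± 1 percentage point)

* the flask with the highest amount of J, in percent of the E charged ("all alike" if they lie within 1.5 percentage points) (Thursday's / Sunday's / Monday's / Saturday's / all alike)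
* final J, as a percentage of the E charged, in Thursday's
* final J, as a percentage of the E charged, in Sunday's
* final J, as a percentage of the E charged, in Monday's
* final J, as a percentage of the E charged, in Saturday's

- the numbers in the tables scatter by 1 percentage point (one standard deviation)
- a reading or a percentage of J counts all its forms, free or not
- a reading of E is of its free form alone

**Step one.** Let k be the first-order rate constant of E's loss. The first violet reading gives 6.77 min⁻¹. The first red reading, at half the concentration, gives 6.73 min⁻¹, about the same. So I take k as independent of concentration.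

**Step two.** I fold the feed and the loss into one number. N = k × feed time, the feed time counted in lifetimes of E (a Damköhler number), is 20.3.

**Step three.** A lifetime of 0.148 min is shorter than the feed, so in Thursday's E leaves nearly as it comes. Its standing amount should be the charge divided by N, 4.93 %.

**Step four.** Thursday's then runs like Sunday's, late by half the feed, 1.50 min. Violet has Sunday's charges, and at 2.50 min it reads J 68.8 %, still rising. So I put Sunday's on top and Thursday's near that reading.

**Step five.** Is N enough? It holds no J. In violet, E is down to 1.0 % at 0.667 min, with J at 22.8 %. In Thursday's, E keeps entering while J grows, and I have not reckoned that meeting from the readings. My figure holds if E ignores J.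

**Step six.** The forecast names Sunday's, with 80 % there, 69 % in Thursday's, 67 % in Monday's and 65 % in Saturday's: “Envelope stepping gives about 69% for Thursday, 67% for Monday and 65% for Saturday”.

**Step seven.** Sunday's gives the most J, 80.2 %, then Monday's 70.9 %, Saturday's 61.5 % and Thursday's 39.8 %.

    E → Z (k = 0.110 s⁻¹)
    D → L (k = 0.0280 s⁻¹)
    Z + L → J (k = 0.230 L mol⁻¹ s⁻¹)
    E + J ⇌ G, settled at all times (K = 11.0 L mol⁻¹)
    E + J → Q (k = 2.60 L mol⁻¹ s⁻¹)
    2 E → X (k = 1.10 × 10⁻⁴ L mol⁻¹ s⁻¹)

Thursday's holds 47.9 % as Q at 4.00 min, more than Sunday's 7.21 %, each Q counted as two. At the end of the feed, 3.00 min, Thursday's E stands at 3.05 %, below the 4.93 % from N. A neighbour of Thursday's charged with a quarter of the E, 0.025 M, keeps N at 20.3, and its Q at 4.00 min is 11.0 %.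

The earlier runs and the new flask were computed on assumed constants, and the scatter is random.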